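**Retrosynthetic overview**

- The target is a (2S)-flavanone (rings A, B and C) whose C8 is joined through one CH2 to C3 of a 4-hydroxy-2-pyrone. The last operations are O-debenzylation and, before it, formation of the CH2–C3(pyrone) bond by acid-catalysed benzylation of the finished pyrone.
- Ring C and its surroundings are cut at three bonds at once (C4–C4a, O1–C8a, C8–CH2). The pieces are 1,5-bis(benzyloxy)-2,4-dibromo-3-fluorobenzene, (3S)-3-hydroxy-N-methoxy-N-methyl-3-phenylpropanamide and ClCH2OMe.
- Enabling feature: C4a, C8a and C8 are three neighbouring carbons of ring A that carry C4, O1 and the bridge CH2, and they are flanked by the C5 and C7 oxygens. This maps onto a symmetric Br–C(F)–Br triad, used first as an aryl anion at C4a and then as a C8≡C8a aryne that takes up O1 at C8a and carbon at C8.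
- Order of ring formation: rings A and B are bought, the pyrone ring is closed in step 2, and ring C is closed last in step 6.
- C2 is bought as ethyl (3S)-3-hydroxy-3-phenylpropanoate. Its C–O bond is never broken, and C4 stays masked while base is present.

Key step: step 6

Remark: flavanone numbering (O1, C2, C3, C4, C4a, C5 to C8, C8a) is used for all compounds of the ring A/ring C series, and the stereocentre of the target SMILES is read as 2S.

**Step 1**
Reactants: 1 methyl 3-oxopentanoate; 2 N-methoxy-N-methylpropanamide
Product: 4 methyl 4-methyl-3,5-dioxoheptanoate, via dilithium dienediolate 3 (not isolated)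
Conditions: LiN(i-Pr)2 (2.2 equiv), THF, −78 → 0 °C; 2 (0.9 equiv), −78 → 0 °C; aq HCl
Reagents that add atoms: none
Why: Claisen-type acylation of a β-keto ester dianion takes place at the more nucleophilic γ-carbon, and the N-methoxy-N-methylamide acylates only once.

**Step 2**
Reactants: 4 methyl 4-methyl-3,5-dioxoheptanoate
Product: 5 6-ethyl-4-hydroxy-5-methyl-2H-pyran-2-one
Conditions: DBU (1.1 equiv), toluene, reflux; aq HCl
Reagents that add atoms: none
Why: Base-induced lactonisation, in which the enolate oxygen on C5 attacks the methyl ester (6-exo-trig) with loss of methanol, and the 4-hydroxy-2-pyrone tautomer is the thermodynamic sink.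

**Step 3**
Reactants: 6 ethyl (3S)-3-hydroxy-3-phenylpropanoate
Product: 7 (3S)-3-hydroxy-N-methoxy-N-methyl-3-phenylpropanamide
Conditions: MeNH(OMe)·HCl (1.6 equiv), i-PrMgCl (4.5 equiv), THF, −20 → 0 °C; aq NH4Cl
Reagents that add atoms: N,O-dimethylhydroxylamine hydrochloride, CNOC.Cl
Why: Ester aminolysis by a magnesium amide made in the flask; the carbinol is only deprotonated, so its S configuration is kept.

**Step 4**
Reactants: 8 5-fluorobenzene-1,3-diol
Product: 9 1,3-bis(benzyloxy)-5-fluorobenzene
Conditions: BnBr (2.2 equiv), K2CO3 (3 equiv), DMF, rt → 50 °C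
Reagents that add atoms: benzyl bromide, BrCc1ccccc1
Why: Williamson ether synthesis on both phenols; benzyl ethers tolerate organolithium reagents at low temperature and leave at the end under neutral conditions.

**Step 5**
Reactants: 9 1,3-bis(benzyloxy)-5-fluorobenzene
Product: 10 1,5-bis(benzyloxy)-2,4-dibromo-3-fluorobenzene
Conditions: NBS (2.05 equiv), MeCN, 0 °C → rt, dark
Reagents that add atoms: N-bromosuccinimide, O=C1CCC(=O)N1Br
Why: Electrophilic aromatic bromination goes twice to the positions para to one benzyloxy group and ortho to the other, beside the small fluorine, and spares the crowded C–H between the two benzyloxy groups, as is usual for 5-substituted resorcinol diethers.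

**Step 6**
Reactants: 10 1,5-bis(benzyloxy)-2,4-dibromo-3-fluorobenzene; 7 (3S)-3-hydroxy-N-methoxy-N-methyl-3-phenylpropanamide
Product: 18 (2S)-5,7-bis(benzyloxy)-8-(methoxymethyl)-2-phenyl-2,3-dihydro-4H-chromen-4-one, via lithium alkoxide 11 (not isolated), via aryllithium 12 (not isolated), via hemiaminal dialkoxide 13 (not isolated), via fluoroaryllithium 14 (not isolated), via aryne 15 (not isolated), via cyclised aryllithium 16 (not isolated), via alkylated hemiaminal alkoxide 17 (not isolated)
Conditions: 7 (1.05 equiv), n-BuLi (1.05 equiv), THF, −78 °C; in a second flask 10, n-BuLi (1.0 equiv), THF, −78 °C; solutions combined at −78 °C; n-BuLi (1.05 equiv), −78 °C, then warmed to −20 °C; ClCH2OMe (1.5 equiv), −78 → 0 °C; poured into cold 1 M aq HCl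
Reagents that add atoms: chloromethyl methyl ether, COCCl
Why: Proposed new method: bromine–lithium exchange at one of the two equivalent C–Br bonds of 10 gives 12, which keeps its fluoride at −78 °C and adds to the N-methoxy-N-methylamide 11 to give the chelated hemiaminal dialkoxide 13, so that C4 stays a masked, non-enolisable sp3 carbon for the rest of the operation. A second exchange gives 14, warming expels LiF to give the C8≡C8a aryne 15, the C2 alkoxide adds to C8a in a 6-exo-dig closure of ring C, and the C8 aryllithium 16 left behind is alkylated by ClCH2OMe to 17 before acid releases the ketone. The side of addition is fixed twice: the inductively withdrawing benzyloxy group on C7, beside C8, makes C8a the more electrophilic aryne carbon and places the carbanion next to oxygen, and the tether from C4a, beside C8a, can reach only C8a, whereas the oxygen and nitrogen on C4 could close only four-membered rings. No stereocentre is created in the isolated product, since C2 comes from 7 with its C–O bond intact, the hemiaminal carbon is transient, and without a free carbonyl neither retro-aldol cleavage nor E1cB opening of ring C can scramble C2. The step needs mono-exchange on the dibromide, which the negative charge built up by the first exchange secures, and the order acylation, aryne formation, alkylation, which the temperature steps secure. The closest known reaction types are the anionic aryne cyclisation of tethered heteroatom nucleophiles with electrophilic trapping of the resulting aryllithium, the ketone synthesis from N-methoxy-N-methylamides, and the use of their tetrahedral adducts as carbonyl masks in one-pot organolithium sequences.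

**Step 7**
Reactants: 18 (2S)-5,7-bis(benzyloxy)-8-(methoxymethyl)-2-phenyl-2,3-dihydro-4H-chromen-4-one; 5 6-ethyl-4-hydroxy-5-methyl-2H-pyran-2-one
Product: 19 3-{[(2S)-5,7-bis(benzyloxy)-4-oxo-2-phenyl-3,4-dihydro-2H-chromen-8-yl]methyl}-6-ethyl-4-hydroxy-5-methyl-2H-pyran-2-one
Conditions: 5 (2 equiv), Sc(OTf)3 (10 mol %), MS 4 Å, MeNO2, rt → 40 °C
Reagents that add atoms: none
Why: Lewis-acid-catalysed Friedel–Crafts-type benzylation of a 4-hydroxy-2-pyrone, in which the CH2–OMe bond ionises easily because the carbon on C8 is ortho to O1 and to the C7 oxygen and para to the C5 oxygen, C3 is the only free nucleophilic carbon of 5, and C2 is safe in acid because the unsubstituted ring B does not support ionisation of C2–O1.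

**Step 8**
Reactants: 19 3-{[(2S)-5,7-bis(benzyloxy)-4-oxo-2-phenyl-3,4-dihydro-2H-chromen-8-yl]methyl}-6-ethyl-4-hydroxy-5-methyl-2H-pyran-2-one
Product: 20 3-{[(2S)-5,7-dihydroxy-4-oxo-2-phenyl-3,4-dihydro-2H-chromen-8-yl]methyl}-6-ethyl-4-hydroxy-5-methyl-2H-pyran-2-one
Conditions: H2 (1 atm), Pd/C (10 wt % Pd), EtOAc–EtOH, rt, stopped at full conversion
Reagents that add atoms: none
Why: Catalytic hydrogenolysis of the two aryl benzyl ethers under neutral conditions avoids the base-induced ring opening that racemises flavanones, and the fully substituted pyrone and the C2–O1 bond should react more slowly.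

**Compound list**

1 | methyl 3-oxopentanoate | CCC(=O)CC(=O)OC | starting material
2 | N-methoxy-N-methylpropanamide | CCC(=O)N(C)OC | starting material
3 | dilithium 1-methoxypenta-1,3-diene-1,3-diolate (dianion of 1) | CC=C(O[Li])C=C(OC)O[Li] | intermediate
4 | methyl 4-methyl-3,5-dioxoheptanoate (racemic, enolisable at C4) | CCC(=O)C(C)C(=O)CC(=O)OC | intermediate
5 | 6-ethyl-4-hydroxy-5-methyl-2H-pyran-2-one | CCc1oc(=O)cc(O)c1C | intermediate
6 | ethyl (3S)-3-hydroxy-3-phenylpropanoate | CCOC(=O)C[C@H](O)c1ccccc1 | starting material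
7 | (3S)-3-hydroxy-N-methoxy-N-methyl-3-phenylpropanamide | CON(C)C(=O)C[C@H](O)c1ccccc1 | intermediate
8 | 5-fluorobenzene-1,3-diol | Oc1cc(O)cc(F)c1 | starting material
9 | 1,3-bis(benzyloxy)-5-fluorobenzene | Fc1cc(OCc2ccccc2)cc(OCc2ccccc2)c1 | intermediate
10 | 1,5-bis(benzyloxy)-2,4-dibromo-3-fluorobenzene | Fc1c(Br)c(OCc2ccccc2)cc(OCc2ccccc2)c1Br | intermediate
11 | lithium alkoxide of 7 | CON(C)C(=O)C[C@H](O[Li])c1ccccc1 | intermediate
12 | [4,6-bis(benzyloxy)-3-bromo-2-fluorophenyl]lithium | [Li]c1c(F)c(Br)c(OCc2ccccc2)cc1OCc1ccccc1 | intermediate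
13 | dilithium salt of (3S)-1-[4,6-bis(benzyloxy)-3-bromo-2-fluorophenyl]-1-[methoxy(methyl)amino]-3-phenylpropane-1,3-diol (C1 undefined) | CON(C)C(O[Li])(C[C@H](O[Li])c1ccccc1)c1c(F)c(Br)c(OCc2ccccc2)cc1OCc1ccccc1 | intermediate
14 | 3-lithio analogue of 13 (Li in place of Br) | CON(C)C(O[Li])(C[C@H](O[Li])c1ccccc1)c1c(F)c([Li])c(OCc2ccccc2)cc1OCc1ccccc1 | intermediate
15 | C8≡C8a aryne, dilithium salt of (3S)-1-[4,6-bis(benzyloxy)-2,3-didehydrophenyl]-1-[methoxy(methyl)amino]-3-phenylpropane-1,3-diol | CON(C)C(O[Li])(C[C@H](O[Li])c1ccccc1)C1=C(OCc2ccccc2)C=C(OCc2ccccc2)C#C1 | intermediate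
16 | lithium (2S)-5,7-bis(benzyloxy)-8-lithio-4-[methoxy(methyl)amino]-2-phenylchroman-4-olate (C4 undefined) | [Li]c1c(OCc2ccccc2)cc(OCc2ccccc2)c2c1O[C@H](c1ccccc1)CC2(O[Li])N(C)OC | intermediate
17 | lithium (2S)-5,7-bis(benzyloxy)-4-[methoxy(methyl)amino]-8-(methoxymethyl)-2-phenylchroman-4-olate (C4 undefined) | COCc1c(OCc2ccccc2)cc(OCc2ccccc2)c2c1O[C@H](c1ccccc1)CC2(O[Li])N(C)OC | intermediate
18 | (2S)-5,7-bis(benzyloxy)-8-(methoxymethyl)-2-phenyl-2,3-dihydro-4H-chromen-4-one | COCc1c(OCc2ccccc2)cc(OCc2ccccc2)c2c1O[C@H](c1ccccc1)CC2=O | intermediate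
19 | 3-{[(2S)-5,7-bis(benzyloxy)-4-oxo-2-phenyl-3,4-dihydro-2H-chromen-8-yl]methyl}-6-ethyl-4-hydroxy-5-methyl-2H-pyran-2-one | CCc1oc(=O)c(Cc2c(OCc3ccccc3)cc(OCc3ccccc3)c3c2O[C@H](c2ccccc2)CC3=O)c(O)c1C | intermediate
20 | 3-{[(2S)-5,7-dihydroxy-4-oxo-2-phenyl-3,4-dihydro-2H-chromen-8-yl]methyl}-6-ethyl-4-hydroxy-5-methyl-2H-pyran-2-one | CCc1oc(=O)c(Cc2c(O)cc(O)c3c2O[C@H](c2ccccc2)CC3=O)c(O)c1C | target

**Step count**

Total step count: 8.
Longest linear sequence: 5 steps (steps 4, 5, 6, 7 and 8, from 8).

**Steps most likely to fail**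

**1. Step 6 (bears the label "Proposed new method:").**

What may go wrong:
- loss of LiF from the first aryllithium before acylation is complete;
- bromine–lithium scrambling between the aryl species in the flask;
- collapse of the hemiaminal alkoxide on warming, followed by enolisation and opening of ring C;
- intermolecular capture of the aryne.

The fallback uses known chemistry. It closes ring C at the achiral chromone level and sets C2 afterwards with a catalyst. It sets out from 10 and comes back at 18.

Mono bromine–lithium exchange (n-BuLi, THF, −78 °C) and acylation with N-methoxy-N-methylacetamide should give 1-[4,6-bis(benzyloxy)-3-bromo-2-fluorophenyl]ethan-1-one F1. Claisen condensation with ethyl formate (NaH, THF) should give 3-[4,6-bis(benzyloxy)-3-bromo-2-fluorophenyl]-3-oxopropanal F2. Its enolate oxygen displaces the fluoride, which the ortho acyl group activates, in an intramolecular SNAr reaction (K2CO3, DMF, 80 °C). This gives 5,7-bis(benzyloxy)-8-bromo-4H-chromen-4-one F3. Stille coupling with Bu3SnCH2OMe (Pd(PPh3)4, toluene, 110 °C) should give 5,7-bis(benzyloxy)-8-(methoxymethyl)-4H-chromen-4-one F4. Enantioselective conjugate addition of PhB(OH)2 then gives 18. The conditions are Pd(OCOCF3)2, the enantiomer of 4-tert-butyl-2-(pyridin-2-yl)-4,5-dihydrooxazole that delivers the 2S product, NH4PF6, H2O, ClCH2CH2Cl, 60 °C.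

**2. Step 7.**

What may go wrong:
- sluggish ionisation of the CH2–OMe bond in the acyl-bearing ring;
- self-condensation by attack of the benzylic electrophile on C6 of a second flavanone;
- acid-induced migration or loss of a benzyl group.

The fallback replaces cationic benzylation by reductive alkylation of an aldehyde. It sets out from 10 and 7 and comes back at 19.

Step 6 is run as written, but 16 is quenched with DMF in place of ClCH2OMe. This gives in the flask the bis(hemiaminal) dialkoxide F5 and, after the acidic work-up, (2S)-5,7-bis(benzyloxy)-4-oxo-2-phenyl-3,4-dihydro-2H-chromene-8-carbaldehyde F6. Organocatalytic reductive alkylation with 5 follows (L-proline cat., diethyl 2,6-dimethyl-1,4-dihydropyridine-3,5-dicarboxylate, CH2Cl2, rt). It proceeds by Knoevenagel condensation to the 3-arylidene-6-ethyl-5-methylpyran-2,4-dione F7, which is reduced in the flask by hydride transfer to 19.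

**3. Step 8.**

What may go wrong:
- over-reduction, that is hydrogenolysis of the benzylic C2–O1 bond;
- saturation of the pyrone C5=C6 bond;
- incomplete cleavage of the hindered C7 benzyl ether.

The fallback changes from reductive to Lewis-acid cleavage. It sets out from 19 and comes back at 20. BCl3 (excess) with pentamethylbenzene as benzyl cation scavenger in CH2Cl2 at −78 °C, followed by a methanol quench at low temperature, should remove both benzyl groups without touching C2. No new compound is made on this way (entry F0).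

**Further compounds**

F1 | step 6 | 1-[4,6-bis(benzyloxy)-3-bromo-2-fluorophenyl]ethan-1-one | CC(=O)c1c(F)c(Br)c(OCc2ccccc2)cc1OCc1ccccc1
F2 | step 6 | 3-[4,6-bis(benzyloxy)-3-bromo-2-fluorophenyl]-3-oxopropanal | O=CCC(=O)c1c(F)c(Br)c(OCc2ccccc2)cc1OCc1ccccc1
F3 | step 6 | 5,7-bis(benzyloxy)-8-bromo-4H-chromen-4-one | O=c1ccoc2c(Br)c(OCc3ccccc3)cc(OCc3ccccc3)c12
F4 | step 6 | 5,7-bis(benzyloxy)-8-(methoxymethyl)-4H-chromen-4-one | COCc1c(OCc2ccccc2)cc(OCc2ccccc2)c2c1occc2=O
F5 | step 7 | bis(hemiaminal) dialkoxide from 16 and DMF | CN(C)C(O[Li])c1c(OCc2ccccc2)cc(OCc2ccccc2)c2c1O[C@H](c1ccccc1)CC2(O[Li])N(C)OC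
F6 | step 7 | (2S)-5,7-bis(benzyloxy)-4-oxo-2-phenyl-3,4-dihydro-2H-chromene-8-carbaldehyde | O=Cc1c(OCc2ccccc2)cc(OCc2ccccc2)c2c1O[C@H](c1ccccc1)CC2=O
F7 | step 7 | 3-{[(2S)-5,7-bis(benzyloxy)-4-oxo-2-phenyl-3,4-dihydro-2H-chromen-8-yl]methylidene}-6-ethyl-5-methyl-2H-pyran-2,4(3H)-dione | CCC1=C(C)C(=O)C(=Cc2c(OCc3ccccc3)cc(OCc3ccccc3)c3c2O[C@H](c2ccccc2)CC3=O)C(=O)O1
F0 | step 8 | none | none
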